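**Plan**

- Retrosynthesis: the C–S and C–N bonds joining ring E (1,1-dioxo-1,4-thiazine) to quinone ring D are cut first, giving quinone 17 and hypotaurine. Ring D of 17 has two adjacent unsubstituted sp2 CH carbons between its two C=O groups, and the ring B lactone C=O, para to the ring C carbon that carries one quinone carbonyl, makes these two carbons unequal.
- Further cuts: the quinone oxygens (from OMe), the C–O bond of a dienyl triflate (ring A diene and ring B enol ester from enone 14), the two C–C bonds of a Robinson annulation (ring A), the lactone C–O bond (ring B), the benzylic C–C(=O) bond, and the two C–C bonds of a Diels–Alder reaction (ring C).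
- Forward order: ring D (as dimethoxybenzene 1), ring C (o-quinodimethane plus alkynoate, then aromatization), ring B (keto lactone 10), ring A (Michael addition and aldol condensation), diene and quinone adjustment, ring E last.
- Stereochemistry: the only stereocentre, the (S) quaternary carbon shared by rings A and B, is set by a catalyst-controlled asymmetric Michael addition (step 6). It carries no hydrogen and is not touched afterwards.

Key step: step 11

Assumption: the catalyst pseudoenantiomer of step 6 is chosen by trial to give the (S) centre, and amide 7 is taken to be commercially available.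

**Step 1**
Reactants: 1 1,4-dimethoxy-2,3-dimethylbenzene
Product: 2 2,3-bis(bromomethyl)-1,4-dimethoxybenzene
Conditions: NBS (2.1 equiv), AIBN (5 mol%), PhCF3, reflux, hν
Reagents that add atoms: N-bromosuccinimide, O=C1CCC(=O)N1Br
Why: Wohl–Ziegler benzylic bromination; radical-chain conditions in a non-polar solvent should favour the two side chains over the electron-rich ring.

**Step 2**
Reactants: 2 2,3-bis(bromomethyl)-1,4-dimethoxybenzene; 3 ethyl pent-2-ynoate
Product: 5 ethyl 3-ethyl-5,8-dimethoxy-1,4-dihydronaphthalene-2-carboxylate, via o-quinodimethane 4 (not isolated)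
Conditions: NaI (5 equiv), 3 (4 equiv), DMF, 70 °C, slow addition of 2
Reagents that add atoms: none
Why: iodide-induced 1,4-elimination of the bis(benzylic) dibromide gives the symmetric o-quinodimethane 4, which should be trapped by the alkynoate in a Diels–Alder reaction that builds ring C with the ester and ethyl groups ortho to each other and without any regiochemical issue.

**Step 3**
Reactants: 5 ethyl 3-ethyl-5,8-dimethoxy-1,4-dihydronaphthalene-2-carboxylate
Product: 6 ethyl 3-ethyl-5,8-dimethoxynaphthalene-2-carboxylate
Conditions: DDQ (1.1 equiv), toluene, rt to 60 °C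
Reagents that add atoms: none
Why: DDQ dehydrogenation of the 1,4-dihydronaphthalene, driven by aromatization of ring C.

**Step 4**
Reactants: 6 ethyl 3-ethyl-5,8-dimethoxynaphthalene-2-carboxylate; 7 2-[(tert-butyldimethylsilyl)oxy]-N-methoxy-N-methylacetamide
Product: 9 ethyl 3-(4-hydroxy-3-oxobutan-2-yl)-5,8-dimethoxynaphthalene-2-carboxylate (racemic), via silyl ether ketone 8 (not isolated)
Conditions: lithium diisopropylamide (1.15 equiv), THF, −78 °C; 7, −78 to −40 °C; then 1 M HCl, THF, rt
Reagents that add atoms: none
Why: lateral lithiation of the ortho-ethyl aryl ester gives an ester-stabilised benzylic anion whose acylation by the N-methoxy-N-methylamide stops at the chelated tetrahedral adduct (Weinreb ketone synthesis), so the enolisable ketone never meets base, and the acidic work-up removes the silyl group.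

**Step 5**
Reactants: 9 ethyl 3-(4-hydroxy-3-oxobutan-2-yl)-5,8-dimethoxynaphthalene-2-carboxylate
Product: 10 racemic keto lactone (seven-membered ring B: aryl–C(=O)–O–CH2–C(=O)–CH(CH3)–aryl, fused to the 6,7-bond of 1,4-dimethoxynaphthalene)
Conditions: Bu2SnO (10 mol%), toluene (0.01 M), reflux, 4 Å MS
Reagents that add atoms: none
Why: tin-alkoxide-mediated intramolecular transesterification (lactonization) of the primary alcohol onto the neighbouring ethyl ester should close ring B with loss of ethanol, and the neutral medium should avoid enol lactone (isocoumarin) formation from the benzylic ketone.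

**Step 6**
Reactants: 10 racemic keto lactone; 11 pent-1-en-3-one
Product: 12 (S)-Michael adduct (keto lactone carrying CH3 and a 3-oxopentyl chain on the former benzylic CH)
Conditions: 11 (1.5 equiv), O-allyl-N-(9-anthracenylmethyl)cinchonidinium or -cinchoninium bromide (10 mol%, the pseudoenantiomer that furnishes (S)-12), Cs2CO3 (0.3 equiv), toluene, −40 °C
Reagents that add atoms: none
Why: asymmetric Michael addition under chiral phase-transfer catalysis (first stage of a Robinson annulation); the benzylic C–H, flanked by the ketone and the arene carrying the ortho lactone carbonyl, is much more acidic than the O–CH2 protons, so the ring-fixed enolate should add through the benzylic carbon while the chiral ammonium ion pair shields one face and sets the (S) quaternary centre.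

**Step 7**
Reactants: 12 (S)-Michael adduct
Product: 14 (S)-tetracyclic enone lactone (ring A = 2-methylcyclohex-2-enone whose C3 carries the lactone O–CH2 and whose C4 is the quaternary carbon), via aldol adduct 13 (not isolated)
Conditions: TsOH·H2O (10 mol%), toluene, reflux, azeotropic removal of water
Reagents that add atoms: none
Why: acid-catalysed intramolecular aldol condensation (second stage of the Robinson annulation) closes ring A as the conjugated tetrasubstituted enone; the alternative bridged aldol from the O–CH2 enol cannot dehydrate to a conjugated enone and should revert.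

**Step 8**
Reactants: 14 (S)-tetracyclic enone lactone
Product: 15 (S)-dienyl triflate (ring A 1-triflyloxy-2-methyl diene conjugated with the ring B enol ester C=CH–O)
Conditions: Tf2O (1.3 equiv), 2,6-di-tert-butyl-4-methylpyridine (1.5 equiv), CH2Cl2, 0 °C to rt
Reagents that add atoms: trifluoromethanesulfonic anhydride, O=S(=O)(C(F)(F)F)OS(=O)(=O)C(F)(F)F
Why: O-triflation of the enone carbonyl followed by loss of a γ-proton from the O–CH2 group on the β-carbon gives the linearly conjugated dienyl triflate (the reaction type that turns steroidal 4-en-3-ones into 3,5-dienyl triflates), which converts the allylic lactone into the dienol lactone in the same step.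

**Step 9**
Reactants: 15 (S)-dienyl triflate
Product: 16 (S)-dimethoxy dienol lactone (rings A, B, C complete; ring D as 1,4-dimethoxybenzene)
Conditions: Pd(OAc)2 (5 mol%), PPh3 (10 mol%), HCO2H (2 equiv), Bu3N (3 equiv), DMF, 60 °C
Reagents that add atoms: none
Why: palladium-catalysed formate reduction of a vinyl triflate (oxidative addition of zerovalent palladium to the C–OTf bond, formate exchange, decarboxylation to a palladium hydride, reductive elimination); the enol ester and aryl ethers should be inert.

**Step 10**
Reactants: 16 (S)-dimethoxy dienol lactone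
Product: 17 (S)-naphthoquinone dienol lactone
Conditions: (NH4)2Ce(NO3)6 (2.5 equiv), MeCN/H2O (3:1), 0 °C, 15 min
Reagents that add atoms: water, O
Why: oxidative demethylation of the 1,4-dimethoxynaphthalene by tetravalent cerium; the electron-rich dimethoxyarene is oxidised at a much lower potential than the dienol ester, and the short cold reaction should spare the lactone.

**Step 11**
Reactants: 17 (S)-naphthoquinone dienol lactone; 18 hypotaurine (2-aminoethanesulfinic acid)
Product: 22 target CNP0348176.1, via sulfonyl hydroquinone 19 (not isolated), via sulfonyl quinone 20 (not isolated), via leuco thiazine hydroquinone 21 (not isolated)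
Conditions: 18 (1.3 equiv), MeCN/EtOH/H2O, NaOAc/AcOH buffer (pH 6), O2 (1 atm), rt to 40 °C
Reagents that add atoms: none
Why: The sulfinate sulfur adds in conjugate fashion to one quinone CH and tautomerization gives sulfonyl hydroquinone 19; oxygen reoxidises it to sulfonyl quinone 20, the pendant amine adds to the neighbouring quinone carbon to give 21, and a second aerobic oxidation gives 22. The closest known reaction type is the hypotaurine annulation of 1,4-naphthoquinones to quinones fused to a 1,1-dioxo-1,4-thiazine ring. Ring E is closed in the C–N bond-forming event, a 6-endo-trig aza-Michael addition onto a carbon activated by both the sulfonyl group and the quinone carbonyl, after intermolecular C–S bond formation. No stereocentre is formed and the quaternary centre is remote from the reacting atoms. The step needs regioselectivity (sulfur on the CH next to the carbonyl that is para to the quaternary-carbon-bearing ring C carbon) and chemoselectivity over aminolysis of the dienol lactone. The lactone C=O, para to the ring C carbon bearing the other quinone carbonyl, makes that enone the better acceptor so the soft sulfinate should add β to it, and at pH 6 the nitrogen is protonated, so sulfur should add first and the lactone should be left alone.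

**Compound list**

1 | 1,4-dimethoxy-2,3-dimethylbenzene | COc1ccc(OC)c(C)c1C | starting material
2 | 2,3-bis(bromomethyl)-1,4-dimethoxybenzene | COc1ccc(OC)c(CBr)c1CBr | intermediate
3 | ethyl pent-2-ynoate | CCC#CC(=O)OCC | starting material
4 | 1,4-dimethoxy-5,6-dimethylidenecyclohexa-1,3-diene (o-quinodimethane) | COC1=CC=C(OC)C(=C)C1=C | intermediate
5 | ethyl 3-ethyl-5,8-dimethoxy-1,4-dihydronaphthalene-2-carboxylate | CCOC(=O)C1=C(CC)Cc2c(OC)ccc(OC)c2C1 | intermediate
6 | ethyl 3-ethyl-5,8-dimethoxynaphthalene-2-carboxylate | CCOC(=O)c1cc2c(OC)ccc(OC)c2cc1CC | intermediate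
7 | 2-[(tert-butyldimethylsilyl)oxy]-N-methoxy-N-methylacetamide | CON(C)C(=O)CO[Si](C)(C)C(C)(C)C | starting material
8 | ethyl 3-[4-(tert-butyldimethylsilyloxy)-3-oxobutan-2-yl]-5,8-dimethoxynaphthalene-2-carboxylate (racemic) | CCOC(=O)c1cc2c(OC)ccc(OC)c2cc1C(C)C(=O)CO[Si](C)(C)C(C)(C)C | intermediate
9 | ethyl 3-(4-hydroxy-3-oxobutan-2-yl)-5,8-dimethoxynaphthalene-2-carboxylate (racemic) | CCOC(=O)c1cc2c(OC)ccc(OC)c2cc1C(C)C(=O)CO | intermediate
10 | racemic keto lactone, 7,10-dimethoxy-5-methylnaphtho[2,3-c]oxepine-1,4(3H,5H)-dione | CC1C(=O)COC(=O)c2cc3c(OC)ccc(OC)c3cc12 | intermediate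
11 | pent-1-en-3-one (ethyl vinyl ketone) | CCC(=O)C=C | starting material
12 | (S)-Michael adduct, (5S)-7,10-dimethoxy-5-methyl-5-(3-oxopentyl)naphtho[2,3-c]oxepine-1,4(3H,5H)-dione | CCC(=O)CC[C@]1(C)C(=O)COC(=O)c2cc3c(OC)ccc(OC)c3cc12 | intermediate
13 | aldol adduct (β-hydroxy ketone, ring A closed, (S) quaternary carbon, new carbinol and methine centres undefined) | O=C1CC[C@]2(C)C(O)(C1C)COC(=O)c1cc3c(OC)ccc(OC)c3cc12 | intermediate
14 | (S)-tetracyclic enone lactone | O=C1CC[C@]2(C)C(=C1C)COC(=O)c1cc3c(OC)ccc(OC)c3cc12 | intermediate
15 | (S)-dienyl triflate | CC1=C(OS(=O)(=O)C(F)(F)F)CC[C@]2(C)C1=COC(=O)c1cc3c(OC)ccc(OC)c3cc12 | intermediate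
16 | (S)-dimethoxy dienol lactone | CC1=CCC[C@]2(C)C1=COC(=O)c1cc3c(OC)ccc(OC)c3cc12 | intermediate
17 | (S)-naphthoquinone dienol lactone | CC1=CCC[C@]2(C)C1=COC(=O)c1cc3C(=O)C=CC(=O)c3cc12 | intermediate
18 | hypotaurine (2-aminoethanesulfinic acid) | NCCS(=O)O | starting material
19 | (S)-sulfonyl hydroquinone (2-aminoethylsulfonyl group on the ring D carbon next to the C–OH that is para to the quaternary-carbon-bearing ring C carbon) | CC1=CCC[C@]2(C)C1=COC(=O)c1cc3c(O)c(S(=O)(=O)CCN)cc(O)c3cc12 | intermediate
20 | (S)-sulfonyl quinone | CC1=CCC[C@]2(C)C1=COC(=O)c1cc3C(=O)C(S(=O)(=O)CCN)=CC(=O)c3cc12 | intermediate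
21 | (S)-leuco thiazine hydroquinone | CC1=CCC[C@]2(C)C1=COC(=O)c1cc3c(O)c4c(c(O)c3cc12)NCCS4(=O)=O | intermediate
22 | target CNP0348176.1, (S) quaternary carbon | CC1=CCC[C@]2(C)C1=COC(=O)c1cc3c(cc12)C(=O)C1=C(C3=O)S(=O)(=O)CCN1 | target

**Step count**

Total steps: 11. Longest linear sequence: 11 steps (from 1).

**Steps most likely to fail**

1. Step 6. Facial discrimination of the planar benzylic enolate by the ion-paired catalyst may be insufficient, or the basic medium may slowly open the lactone. Fallback: setting out from 10, an achiral amine base (DBU, catalytic, MeCN, 0 °C) should give the racemic Michael adduct F1 with 11. The enantiomers of F1 would then be separated by preparative chromatography on a chiral stationary phase, and the (S)-enantiomer is 12, where the route is rejoined. This replaces catalyst-controlled induction by resolution.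

2. Step 8. Proton loss may occur from the ring CH2 next to the carbonyl instead of from the O–CH2 group, which would give the cross-conjugated cyclohexadienyl triflate and leave the lactone at the allylic level. Fallback: setting out from 14, a Luche reduction (NaBH4, CeCl3·7H2O, MeOH, −20 °C) should give the allylic alcohol F2. Treatment with 2,4-dinitrobenzenesulfenyl chloride and Et3N in 1,2-dichloroethane gives the allylic sulfenate F3, which on warming should undergo the [2,3]-sigmatropic sulfenate-to-sulfoxide shift (Mislow–Evans type) to the tertiary allylic sulfoxide F4 on the former β-carbon. The only β-hydrogens of F4 are on the O–CH2 group, so thermal syn-elimination can only give the diene of 16, where the route is rejoined. This is a regiospecific 1,4-dehydration in place of the triflate reduction.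

3. Step 11. Nitrogen may compete with sulfur in the first addition (leading to the other regioisomer), and the free amine may open the dienol lactone. Fallback: setting out from 18, Boc2O and NaHCO3 in dioxane/water should give sodium 2-[(tert-butoxycarbonyl)amino]ethanesulfinate F5, a sulfur-only nucleophile. Its conjugate addition to 17 (AcOH, MeCN/H2O) should give the protected sulfonyl hydroquinone F6 under the same electronic bias, and Ag2O oxidation gives the protected sulfonyl quinone F7. CF3CO2H in CH2Cl2 then removes the carbamate to release 20 as its ammonium salt, where the route is rejoined; buffering to pH 6 under air completes ring closure and oxidation to 22.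

**Further compounds**

F1 | step 6 | racemic Michael adduct | CCC(=O)CCC1(C)C(=O)COC(=O)c2cc3c(OC)ccc(OC)c3cc12
F2 | step 8 | allylic alcohol from 14 (carbinol configuration undefined) | OC1CC[C@]2(C)C(=C1C)COC(=O)c1cc3c(OC)ccc(OC)c3cc12
F3 | step 8 | allylic 2,4-dinitrobenzenesulfenate of F2 | [O-][N+](=O)c1ccc(SOC2CC[C@]3(C)C(=C2C)COC(=O)c2cc4c(OC)ccc(OC)c4cc23)c(c1)[N+](=O)[O-]
F4 | step 8 | tertiary allylic 2,4-dinitrophenyl sulfoxide (sulfur on the former enone β-carbon) | CC1=CCC[C@]2(C)C1(S(=O)c1ccc(cc1[N+](=O)[O-])[N+](=O)[O-])COC(=O)c1cc3c(OC)ccc(OC)c3cc12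
F5 | step 11 | sodium 2-[(tert-butoxycarbonyl)amino]ethanesulfinate | CC(C)(C)OC(=O)NCCS(=O)[O-].[Na+]
F6 | step 11 | N-Boc sulfonyl hydroquinone | CC1=CCC[C@]2(C)C1=COC(=O)c1cc3c(O)c(S(=O)(=O)CCNC(=O)OC(C)(C)C)cc(O)c3cc12
F7 | step 11 | N-Boc sulfonyl quinone | CC1=CCC[C@]2(C)C1=COC(=O)c1cc3C(=O)C(S(=O)(=O)CCNC(=O)OC(C)(C)C)=CC(=O)c3cc12
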